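**Retrosynthetic overview**

1. Target: (4S,5R,9S,10R,13R)-13-hydroxylabd-8(17)-ene-15,19-dioic acid. The two acids are unmasked last from a C19 nitrile and a C15 alcohol; C17 comes from Wittig methylenation of a C8 ketone, C18 from methylation at C4, and the C20 methyl from a formyl group.
2. Ring A is closed second, by intramolecular alkylation of the C4 nitrile carbanion with a C3 chloride (bond C3–C4), on a cyclohexane that already carries C5, C9 and C10.
3. Ring B is closed first, in the key step, by a formal [3+3] union that forms C7–C8 and C5–C10: a γ-nitro aldehyde (nitronate carbon C8, aldehyde α-carbon C10) plus penta-2,4-dienenitrile (δ-carbon C7, β-carbon C5; the nitrile carbon is C19).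
4. Enabling feature: in ring B the exocyclic-methylene carbon C8 and the methyl-bearing quaternary C10 flank C9, C7 and C5 flank C6, and C4 bears the carboxyl. C8 can therefore be carried as a nitro carbon (nucleophile, later ketone), C10 as the α-carbon of a C20 formyl group, and C4–C7 as a conjugated dienenitrile.
5. Stereocontrol: C13 from (R)-linalool, C9 from an organocatalytic Michael addition, C5 and C10 from C9 in the key step, C4 from equatorial methylation. The γ-nitro aldehyde comes from 5-chloropentanal and a linalool-derived nitroalkene.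

Key step: step 7

Remark: locants C1 to C20 follow the labdane skeleton; commercial penta-2,4-dienenitrile is taken as its E/Z mixture, which is acceptable because both isomers should converge on the same conjugated nitrile in step 7.

**Route**

Step 1
Reactants: 1 (R)-(−)-linalool
Product: 3 (3R)-3,7-dimethyloct-6-ene-1,3-diol, via bis-boron adduct 2 (not isolated)
Conditions: 9-BBN (2.2 equiv), THF, 0 °C to rt; then NaOH, H2O2, 0 °C
Reagents that add atoms: hydrogen peroxide (OO)
Why: Hydroboration–oxidation: 9-BBN should add anti-Markovnikov to the monosubstituted vinyl group far faster than to the trisubstituted alkene, and oxidation of the C–B bond gives the primary alcohol (later C15) while the carbinol stereocentre (later C13) is not touched.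

Step 2
Reactants: 3 (3R)-3,7-dimethyloct-6-ene-1,3-diol
Product: 4 (4R)-2,2,4-trimethyl-4-(4-methylpent-3-en-1-yl)-1,3-dioxane
Conditions: 2,2-dimethoxypropane, PPTS (cat.), CH2Cl2, rt
Reagents that add atoms: 2,2-dimethoxypropane (COC(C)(C)OC)
Why: Acid-catalysed acetal exchange should tie the 1,3-diol into a six-membered acetonide that masks the tertiary and the primary hydroxyl group at once; no stereocentre is formed.

Step 3
Reactants: 4 (4R)-2,2,4-trimethyl-4-(4-methylpent-3-en-1-yl)-1,3-dioxane
Product: 6 3-[(4R)-2,2,4-trimethyl-1,3-dioxan-4-yl]propanal, via ozonide 5 (not isolated)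
Conditions: O3, CH2Cl2, −78 °C; then Me2S, −78 °C to rt
Reagents that add atoms: ozone ([O-][O+]=O)
Why: Ozonolysis with reductive work-up should cleave the only alkene to the aldehyde (its carbon is the later C9) and acetone, the acetonide being inert to ozone and Me2S.

Step 4
Reactants: 6 3-[(4R)-2,2,4-trimethyl-1,3-dioxan-4-yl]propanal
Product: 8 (4R)-2,2,4-trimethyl-4-[(3E)-4-nitrobut-3-en-1-yl]-1,3-dioxane, via nitro alcohol 7 (not isolated)
Conditions: MeNO2, Et3N (cat.), THF, 0 °C; then MsCl, Et3N, CH2Cl2, 0 °C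
Reagents that add atoms: nitromethane (C[N+](=O)[O-])
Why: Henry reaction of the aldehyde with nitromethane (its carbon is the later C8) followed by mesylation and E1cB elimination should give the conjugated (E)-nitroalkene, the thermodynamically favoured geometry.

Step 5
Reactants: 9 5-chloropentan-1-ol
Product: 10 5-chloropentanal
Conditions: TEMPO (cat.), PhI(OAc)2, CH2Cl2, rt
Reagents that add atoms: none
Why: Nitroxyl-catalysed alcohol oxidation with PhI(OAc)2 as terminal oxidant should stop at the aldehyde and leave the alkyl chloride untouched.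

Step 6
Reactants: 8 (4R)-2,2,4-trimethyl-4-[(3E)-4-nitrobut-3-en-1-yl]-1,3-dioxane; 10 5-chloropentanal
Product: 11 (2R,3R)-2-(3-chloropropyl)-3-(nitromethyl)-5-[(4R)-2,2,4-trimethyl-1,3-dioxan-4-yl]pentanal
Conditions: (S)-α,α-diphenylprolinol trimethylsilyl ether (10 mol %), 4-nitrophenol (10 mol %), toluene, 0 °C to rt
Reagents that add atoms: none
Why: Enamine-mediated asymmetric Michael addition: the (E)-enamine of 10 formed with the (S)-diarylprolinol silyl ether should attack the nitroalkene from the face not shielded by the diaryl(silyloxy)methyl group through the usual synclinal transition state, which sets C9 (the syn adduct is expected; the epimerisable α-centre, the later C10, is set only in step 7).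

Step 7
Reactants: 11 (2R,3R)-2-(3-chloropropyl)-3-(nitromethyl)-5-[(4R)-2,2,4-trimethyl-1,3-dioxan-4-yl]pentanal; 12 penta-2,4-dienenitrile
Product: 15 1-(3-chloropropyl)-2-(cyanomethyl)-5-nitro-6-{2-[(4R)-2,2,4-trimethyl-1,3-dioxan-4-yl]ethyl}cyclohexane-1-carbaldehyde, via dienenitrile adduct 13 (not isolated), via conjugated nitrile 14 (not isolated)
Conditions: DBU (0.5 equiv), BHT (trace), MeCN, 0 °C to 40 °C
Reagents that add atoms: none
Why: Proposed new method: DBU generates the nitronate of 11, which should add in 1,6-fashion to the terminal CH2 of dienenitrile 12 to form C7–C8 (adduct 13), and base-mediated migration of the C5=C6 double bond into conjugation then gives enenitrile 14, whose acceptor carbon C5 lies six atoms from the enolisable formyl-bearing carbon. The enolate of the α-branched aldehyde should then close ring B by an intramolecular Michael addition onto C5 (6-exo-trig), creating the quaternary C10 and the C5–C10 bond. Each half has close precedent (base-mediated 1,6-conjugate addition of nitroalkanes to dienyl acceptors, cyanoethylation of α-branched aldehydes, nitro-Michael/Michael cyclohexane annulations of γ-nitro carbonyl compounds), but their combination with a dienenitrile acting as a 1,3-bis-electrophile is new. C5 and C10 should be set by the stereocentre C9 through a chair transition state in which the C9 side chain, the chloropropyl arm on C10 and the forming cyanomethyl arm on C5 are equatorial and the flat enolate carbon (the later C20) is axial; C8 equilibrates through its nitronate to the equatorial nitro epimer, and both C10 epimers of 11 converge through one enolate. The step needs δ- over β-attack in the first addition, which the unsubstituted diene terminus and the extended anion should secure, and C- over O-attack of the enolate, which the six-membered ring size should secure.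

Step 8
Reactants: 15 1-(3-chloropropyl)-2-(cyanomethyl)-5-nitro-6-{2-[(4R)-2,2,4-trimethyl-1,3-dioxan-4-yl]ethyl}cyclohexane-1-carbaldehyde
Product: 17 2-[2-(3-chloropropyl)-2-methyl-4-nitro-3-{2-[(4R)-2,2,4-trimethyl-1,3-dioxan-4-yl]ethyl}cyclohexyl]acetonitrile, via tosylhydrazone 16 (not isolated)
Conditions: TsNHNH2, EtOH, 50 °C; then catecholborane, CHCl3, 0 °C; NaOAc·3H2O, reflux
Reagents that add atoms: none
Why: Reductive deoxygenation through the tosylhydrazone (hydride addition to C=N, then loss of sulfinate and N2) should turn the non-enolisable formyl group into the C20 methyl without touching nitro, nitrile, chloride or acetonide.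

Step 9
Reactants: 17 2-[2-(3-chloropropyl)-2-methyl-4-nitro-3-{2-[(4R)-2,2,4-trimethyl-1,3-dioxan-4-yl]ethyl}cyclohexyl]acetonitrile
Product: 18 4a-methyl-6-nitro-5-{2-[(4R)-2,2,4-trimethyl-1,3-dioxan-4-yl]ethyl}decahydronaphthalene-1-carbonitrile
Conditions: LiN(i-Pr)2 (2.2 equiv), THF, −78 °C to 0 °C; AcOH quench
Reagents that add atoms: none
Why: Intramolecular alkylation of a metalated nitrile: the first equivalent of base forms the nitronate (a poor carbon nucleophile), the second forms the α-cyano carbanion, which should displace chloride in a 6-exo-tet closure of ring A; the trans ring fusion follows from the equatorial arms on C5 and C10, and the C4 configuration is left open because it is set in step 12.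

Step 10
Reactants: 18 4a-methyl-6-nitro-5-{2-[(4R)-2,2,4-trimethyl-1,3-dioxan-4-yl]ethyl}decahydronaphthalene-1-carbonitrile
Product: 20 4a-methyl-6-oxo-5-{2-[(4R)-2,2,4-trimethyl-1,3-dioxan-4-yl]ethyl}decahydronaphthalene-1-carbonitrile, via potassium nitronate 19 (not isolated)
Conditions: KOH, MeOH, 0 °C; then KMnO4, MgSO4, H2O, 0 °C
Reagents that add atoms: KMnO4 ([K+].[O-][Mn](=O)(=O)=O)
Why: Oxidative Nef reaction: the nitronate C=N bond should be cleaved by KMnO4 to the C8 ketone, and the adjacent C9 keeps (or equilibrates to) the required configuration with the side chain equatorial.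

Step 11
Reactants: 20 4a-methyl-6-oxo-5-{2-[(4R)-2,2,4-trimethyl-1,3-dioxan-4-yl]ethyl}decahydronaphthalene-1-carbonitrile
Product: 21 4a-methyl-6-methylidene-5-{2-[(4R)-2,2,4-trimethyl-1,3-dioxan-4-yl]ethyl}decahydronaphthalene-1-carbonitrile
Conditions: Ph3PCH3Br, KOt-Bu, THF, 0 °C to reflux
Reagents that add atoms: methyltriphenylphosphonium bromide (C[P+](c1ccccc1)(c1ccccc1)c1ccccc1.[Br-])
Why: Wittig methylenation of the hindered ketone with the unstabilised ylide should install the exocyclic C8=C17 alkene, a standard operation on decalin ketones of this type; any base-induced equilibration at C9 favours the required equatorial side chain.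

Step 12
Reactants: 21 4a-methyl-6-methylidene-5-{2-[(4R)-2,2,4-trimethyl-1,3-dioxan-4-yl]ethyl}decahydronaphthalene-1-carbonitrile
Product: 23 (1S,4aR,5S,8aR)-1,4a-dimethyl-6-methylidene-5-{2-[(4R)-2,2,4-trimethyl-1,3-dioxan-4-yl]ethyl}decahydronaphthalene-1-carbonitrile, via lithiated nitrile 22 (not isolated)
Conditions: LiN(i-Pr)2, THF, −78 °C; then MeI, −78 °C to 0 °C
Reagents that add atoms: iodomethane (CI)
Why: Alkylation of a metalated nitrile: MeI should approach the planar keteniminate along the equatorial α trajectory, anti to the axial C20 methyl (1,3-diaxial), so that the new methyl becomes equatorial and the nitrile (the later C19 carboxyl) axial, which sets C4.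

Step 13
Reactants: 23 (1S,4aR,5S,8aR)-1,4a-dimethyl-6-methylidene-5-{2-[(4R)-2,2,4-trimethyl-1,3-dioxan-4-yl]ethyl}decahydronaphthalene-1-carbonitrile
Product: 26 (1S,4aR,5S,8aR)-5-[(3R)-3,5-dihydroxy-3-methylpentyl]-1,4a-dimethyl-6-methylidenedecahydronaphthalene-1-carbaldehyde, via aluminium aldimine 24 (not isolated), via acetonide aldehyde 25 (not isolated)
Conditions: i-Bu2AlH, toluene, −78 °C to 0 °C; then AcOH/THF/H2O, 40 °C
Reagents that add atoms: water (O)
Why: Partial reduction of the hindered nitrile by i-Bu2AlH stops at the aluminated aldimine, and the aqueous acetic acid work-up should hydrolyse both the imine to the aldehyde and the acetonide to the diol without isomerising the exocyclic alkene.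

Step 14
Reactants: 26 (1S,4aR,5S,8aR)-5-[(3R)-3,5-dihydroxy-3-methylpentyl]-1,4a-dimethyl-6-methylidenedecahydronaphthalene-1-carbaldehyde
Product: 27 (1S,4aR,5S,8aR)-5-[(3R)-3-hydroxy-3-methyl-5-oxopentyl]-1,4a-dimethyl-6-methylidenedecahydronaphthalene-1-carbaldehyde
Conditions: TEMPO (cat.), PhI(OAc)2, CH2Cl2, rt
Reagents that add atoms: none
Why: Nitroxyl-catalysed alcohol oxidation should convert only the primary alcohol into the aldehyde, the tertiary alcohol and the alkene being inert.

Step 15
Reactants: 27 (1S,4aR,5S,8aR)-5-[(3R)-3-hydroxy-3-methyl-5-oxopentyl]-1,4a-dimethyl-6-methylidenedecahydronaphthalene-1-carbaldehyde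
Product: 28 (1S,4aR,5S,8aR)-5-[(3R)-4-carboxy-3-hydroxy-3-methylbutyl]-1,4a-dimethyl-6-methylidenedecahydronaphthalene-1-carboxylic acid
Conditions: NaClO2, NaH2PO4, 2-methylbut-2-ene, t-BuOH/H2O, 0 °C to rt
Reagents that add atoms: sodium chlorite ([Na+].[O-]Cl=O)
Why: Pinnick oxidation should convert both aldehydes into the carboxylic acids, 2-methylbut-2-ene scavenging hypochlorous acid so that the exocyclic alkene and the tertiary alcohol survive.

**Compound list**

1 | (R)-(−)-linalool, (3R)-3,7-dimethylocta-1,6-dien-3-ol | CC(C)=CCC[C@@](C)(O)C=C | starting material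
2 | bis-boron adduct of 1 (9-BBN borinate at the tertiary oxygen, 9-BBN alkylborane at the terminal carbon) | CC(C)=CCC[C@@](C)(OB1C2CCCC1CCC2)CCB1C2CCCC1CCC2 | intermediate
3 | (3R)-3,7-dimethyloct-6-ene-1,3-diol | CC(C)=CCC[C@@](C)(O)CCO | intermediate
4 | (4R)-2,2,4-trimethyl-4-(4-methylpent-3-en-1-yl)-1,3-dioxane | CC(C)=CCC[C@@]1(C)OC(C)(C)OCC1 | intermediate
5 | ozonide of 4: 3,3-dimethyl-5-{2-[(4R)-2,2,4-trimethyl-1,3-dioxan-4-yl]ethyl}-1,2,4-trioxolane | CC1(C)OOC(CC[C@@]2(C)OC(C)(C)OCC2)O1 | intermediate
6 | 3-[(4R)-2,2,4-trimethyl-1,3-dioxan-4-yl]propanal | O=CCC[C@@]1(C)OC(C)(C)OCC1 | intermediate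
7 | 1-nitro-4-[(4R)-2,2,4-trimethyl-1,3-dioxan-4-yl]butan-2-ol (both carbinol epimers) | [O-][N+](=O)CC(O)CC[C@@]1(C)OC(C)(C)OCC1 | intermediate
8 | (4R)-2,2,4-trimethyl-4-[(3E)-4-nitrobut-3-en-1-yl]-1,3-dioxane | [O-][N+](=O)/C=C/CC[C@@]1(C)OC(C)(C)OCC1 | intermediate
9 | 5-chloropentan-1-ol | OCCCCCCl | starting material
10 | 5-chloropentanal | O=CCCCCCl | intermediate
11 | (2R,3R)-2-(3-chloropropyl)-3-(nitromethyl)-5-[(4R)-2,2,4-trimethyl-1,3-dioxan-4-yl]pentanal | O=C[C@H](CCCCl)[C@@H](CC[C@@]1(C)OC(C)(C)OCC1)C[N+](=O)[O-] | intermediate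
12 | penta-2,4-dienenitrile (E/Z mixture) | C=CC=CC#N | starting material
13 | dienenitrile adduct: (3R)-2-(3-chloropropyl)-3-[(3E)-5-cyano-1-nitropent-3-en-1-yl]-5-[(4R)-2,2,4-trimethyl-1,3-dioxan-4-yl]pentanal (mixture at the formyl-bearing and nitro-bearing carbons) | O=CC(CCCCl)[C@@H](CC[C@@]1(C)OC(C)(C)OCC1)C(C/C=C/CC#N)[N+](=O)[O-] | intermediate
14 | conjugated nitrile: (3R)-2-(3-chloropropyl)-3-[(4E)-5-cyano-1-nitropent-4-en-1-yl]-5-[(4R)-2,2,4-trimethyl-1,3-dioxan-4-yl]pentanal (mixture at the formyl-bearing and nitro-bearing carbons) | O=CC(CCCCl)[C@@H](CC[C@@]1(C)OC(C)(C)OCC1)C(CC/C=C/C#N)[N+](=O)[O-] | intermediate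
15 | 1-(3-chloropropyl)-2-(cyanomethyl)-5-nitro-6-{2-[(4R)-2,2,4-trimethyl-1,3-dioxan-4-yl]ethyl}cyclohexane-1-carbaldehyde (formyl axial; nitro group and the three carbon arms equatorial; ring atoms are C10, C5, C6, C7, C8, C9) | [O-][N+](=O)[C@@H]1CC[C@@H](CC#N)[C@](C=O)(CCCCl)[C@H]1CC[C@@]2(C)OC(C)(C)OCC2 | intermediate
16 | (E)-4-methylbenzenesulfonylhydrazone of 15 | [O-][N+](=O)[C@@H]1CC[C@@H](CC#N)[C@](/C=N/NS(=O)(=O)c2ccc(C)cc2)(CCCCl)[C@H]1CC[C@@]3(C)OC(C)(C)OCC3 | intermediate
17 | 2-[2-(3-chloropropyl)-2-methyl-4-nitro-3-{2-[(4R)-2,2,4-trimethyl-1,3-dioxan-4-yl]ethyl}cyclohexyl]acetonitrile (methyl axial; other substituents equatorial) | [O-][N+](=O)[C@@H]1CC[C@@H](CC#N)[C@](C)(CCCCl)[C@H]1CC[C@@]2(C)OC(C)(C)OCC2 | intermediate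
18 | 4a-methyl-6-nitro-5-{2-[(4R)-2,2,4-trimethyl-1,3-dioxan-4-yl]ethyl}decahydronaphthalene-1-carbonitrile (trans-fused; 4a-methyl β, 8a-H α, 5-side chain β equatorial; epimers at C1 and C6) | [O-][N+](=O)C1CC[C@@H]2[C@](C)(CCCC2C#N)[C@H]1CC[C@@]3(C)OC(C)(C)OCC3 | intermediate
19 | potassium nitronate of 18 | [K+].[O-][N+]([O-])=C1CC[C@@H]2[C@](C)(CCCC2C#N)[C@H]1CC[C@@]3(C)OC(C)(C)OCC3 | intermediate
20 | 4a-methyl-6-oxo-5-{2-[(4R)-2,2,4-trimethyl-1,3-dioxan-4-yl]ethyl}decahydronaphthalene-1-carbonitrile (ring stereocentres as in 18; epimers at C1) | O=C1CC[C@@H]2[C@](C)(CCCC2C#N)[C@H]1CC[C@@]3(C)OC(C)(C)OCC3 | intermediate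
21 | 4a-methyl-6-methylidene-5-{2-[(4R)-2,2,4-trimethyl-1,3-dioxan-4-yl]ethyl}decahydronaphthalene-1-carbonitrile (ring stereocentres as in 18; epimers at C1) | C=C1CC[C@@H]2[C@](C)(CCCC2C#N)[C@H]1CC[C@@]3(C)OC(C)(C)OCC3 | intermediate
22 | N-lithio keteniminate of 21 | C=C1CC[C@@H]2[C@](C)(CCCC2=C=N[Li])[C@H]1CC[C@@]3(C)OC(C)(C)OCC3 | intermediate
23 | (1S,4aR,5S,8aR)-1,4a-dimethyl-6-methylidene-5-{2-[(4R)-2,2,4-trimethyl-1,3-dioxan-4-yl]ethyl}decahydronaphthalene-1-carbonitrile | C=C1CC[C@@H]2[C@](C)(CCC[C@]2(C)C#N)[C@H]1CC[C@@]3(C)OC(C)(C)OCC3 | intermediate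
24 | N-(diisobutylalumanyl) aldimine of 23 | C=C1CC[C@@H]2[C@](C)(CCC[C@]2(C)C=N[Al](CC(C)C)CC(C)C)[C@H]1CC[C@@]3(C)OC(C)(C)OCC3 | intermediate
25 | (1S,4aR,5S,8aR)-1,4a-dimethyl-6-methylidene-5-{2-[(4R)-2,2,4-trimethyl-1,3-dioxan-4-yl]ethyl}decahydronaphthalene-1-carbaldehyde | C=C1CC[C@@H]2[C@](C)(CCC[C@]2(C)C=O)[C@H]1CC[C@@]3(C)OC(C)(C)OCC3 | intermediate
26 | (1S,4aR,5S,8aR)-5-[(3R)-3,5-dihydroxy-3-methylpentyl]-1,4a-dimethyl-6-methylidenedecahydronaphthalene-1-carbaldehyde | C=C1CC[C@@H]2[C@](C)(CCC[C@]2(C)C=O)[C@H]1CC[C@@](C)(O)CCO | intermediate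
27 | (1S,4aR,5S,8aR)-5-[(3R)-3-hydroxy-3-methyl-5-oxopentyl]-1,4a-dimethyl-6-methylidenedecahydronaphthalene-1-carbaldehyde | C=C1CC[C@@H]2[C@](C)(CCC[C@]2(C)C=O)[C@H]1CC[C@@](C)(O)CC=O | intermediate
28 | (1S,4aR,5S,8aR)-5-[(3R)-4-carboxy-3-hydroxy-3-methylbutyl]-1,4a-dimethyl-6-methylidenedecahydronaphthalene-1-carboxylic acid | C=C1CC[C@@H]2[C@](C)(CCC[C@]2(C)C(=O)O)[C@H]1CC[C@@](C)(O)CC(=O)O | target

**Count of steps and risks**

Total step count: 15. Longest linear sequence: 14 steps (from 1 through steps 1 to 4 and 6 to 15).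

The three steps most likely to fail are taken in turn below, the riskiest first.

The first is step 7, which bears the label of a proposed new method. The nitronate may attack the β-carbon of the dienenitrile instead of the terminal carbon, the dienenitrile may oligomerise, the aldehyde enolate may be O-alkylated by the chloride before ring closure, or the sequence may stall after the first addition because the conjugated nitrile is a weak acceptor. The fallback uses known reactions only; it sets out from 11 and comes back to the route at 15. Conjugate addition of the nitronate of 11 to acrolein (Et3N cat., MeCN, 0 °C) should give the nitro dialdehyde F1. A Horner–Wadsworth–Emmons reaction with one equivalent of diethyl cyanomethylphosphonate (LiCl, DBU, MeCN, 0 °C) should take place at the unhindered linear aldehyde faster than at the α-branched one and give the conjugated nitrile 14 as an isolated compound. Ring closure through the aldehyde enolate (DBU, MeCN, rt to 40 °C), the intramolecular form of the classical base-catalysed cyanoethylation of α-branched aldehydes, should then deliver 15.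

The second is step 9. The chloride may alkylate the nitronate at carbon or oxygen, or hydrogen chloride may be eliminated, in competition with the nitrile carbanion. The fallback sets out from 17, removes the nitro group before any carbanion chemistry, and comes back to the route at 21. A Nef reaction (KOH, MeOH; then KMnO4, MgSO4, 0 °C) should give the chloro ketone F2, Wittig methylenation with salt-free Ph3P=CH2 (THF, 0 °C to rt) should give the chloro alkene F3, and ring closure of its α-cyano carbanion with LiN(i-Pr)2 (THF, −78 °C to 0 °C) should then give 21 directly.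

The third is step 8. Condensation at the hindered neopentyl formyl group may stay incomplete, or the reduction may stop at the hydrazine or alcohol level. The fallback sets out from 15 and comes back to the route at 17. Reduction with NaBH4 (MeOH, 0 °C) should give the neopentyl alcohol F4, and iodination (PPh3, I2, imidazole, toluene, 80 °C) should give the neopentyl iodide F5. Radical reduction at room temperature (Bu3SnH, Et3B, air, toluene) should then give 17, because iodine-atom abstraction is far faster than any reaction of the stannyl radical with the secondary nitro group, the nitrile or the primary chloride.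

Further compounds
F1 | step 7 | (3R)-2-(3-chloropropyl)-3-(1-nitro-4-oxobutyl)-5-[(4R)-2,2,4-trimethyl-1,3-dioxan-4-yl]pentanal | O=CC(CCCCl)[C@@H](CC[C@@]1(C)OC(C)(C)OCC1)C(CCC=O)[N+](=O)[O-]
F2 | step 9 | 2-[2-(3-chloropropyl)-2-methyl-4-oxo-3-{2-[(4R)-2,2,4-trimethyl-1,3-dioxan-4-yl]ethyl}cyclohexyl]acetonitrile | O=C1CC[C@@H](CC#N)[C@](C)(CCCCl)[C@H]1CC[C@@]2(C)OC(C)(C)OCC2
F3 | step 9 | 2-[2-(3-chloropropyl)-2-methyl-4-methylidene-3-{2-[(4R)-2,2,4-trimethyl-1,3-dioxan-4-yl]ethyl}cyclohexyl]acetonitrile | C=C1CC[C@@H](CC#N)[C@](C)(CCCCl)[C@H]1CC[C@@]2(C)OC(C)(C)OCC2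
F4 | step 8 | 2-[2-(3-chloropropyl)-2-(hydroxymethyl)-4-nitro-3-{2-[(4R)-2,2,4-trimethyl-1,3-dioxan-4-yl]ethyl}cyclohexyl]acetonitrile | [O-][N+](=O)[C@@H]1CC[C@@H](CC#N)[C@](CO)(CCCCl)[C@H]1CC[C@@]2(C)OC(C)(C)OCC2
F5 | step 8 | 2-[2-(3-chloropropyl)-2-(iodomethyl)-4-nitro-3-{2-[(4R)-2,2,4-trimethyl-1,3-dioxan-4-yl]ethyl}cyclohexyl]acetonitrile | [O-][N+](=O)[C@@H]1CC[C@@H](CC#N)[C@](CI)(CCCCl)[C@H]1CC[C@@]2(C)OC(C)(C)OCC2
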